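**One share.** Cedar had made more product than alder by 30.0 min, 25.6 % against 9.5 %. I called the pool whatever had been dosed and was not yet product. Electrophile over pool read 0.538 in cedar and 0.540 in alder. I named this reading the free share, s.

| setting | alder | cedar | delta | theta |
|---|---|---|---|---|
| electrophile | 0.20 M (fed, over 40 min) | 0.20 M (fed, over 40 min) | 0.20 M (fed, over 40 min) | 0.20 M (fed, over 40 min) |
| nucleophile | 0.11 M | 0.34 M | 0.210 M | 0.420 M |
| remark | run made earlier; the fed solution adds 0.50 times the starting volume | run made earlier; the fed solution adds 0.50 times the starting volume | the fed solution adds 0.50 times the starting volume | the fed solution adds 0.50 times the starting volume |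
| time |  |  | 40 min | 40 min |

| run | time / min | electrophile / % | product / % |
|---|---|---|---|
| alder | 5.00 | 8.6 | 0.4 |
| alder | 10.0 | 15.2 | 2.8 |
| alder | 15.0 | 20.6 | 4.2 |
| alder | 20.0 | 25.5 | 6.3 |
| alder | 25.0 | 30.0 | 8.1 |
| alder | 30.0 | 35.4 | 9.5 |
| cedar | 2.50 | 4.3 | 0.8 |
| cedar | 4.00 | 7.0 | 1.3 |
| cedar | 6.00 | 9.9 | 1.8 |
| cedar | 10.0 | 12.0 | 5.8 |
| cedar | 15.0 | 16.5 | 10.7 |
| cedar | 30.0 | 26.6 | 25.6 |

(standard deviation of a reading: 0.5 percentage points)

- amounts are per litre of the starting volume; all of the dose is in the solution fed
- what has gone from electrophile into another species counts as reacted, even if it can come back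
- percentages count the whole charge, also what has not yet gone in

1. part of the electrophile that has reacted at the end, delta
2. part of the electrophile that has reacted at the end, theta
3. what raising the concentration of nucleophile from its lowest to its highest value here does to the part of the electrophile that has reacted (changes below 5 percentage points count as none) (it rises / it falls / no change)

**Pool constant.** I took the reacted part at the end of dosing as one minus s times the pool. So I needed the pool. I let it turn into product at g[nucleophile] per minute, a pseudo-first-order loss, and took [nucleophile] as charge over mean volume. With x as that rate times the time, mean age makes pool over dosed part the exponential of minus x over 2. Cedar gave g = 0.0972 M⁻¹ min⁻¹, and alder gave 0.0975 M⁻¹ min⁻¹.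

**First numbers.** Delta had x = 0.653 and theta had x = 1.31. That gave 61.2 % reacted for delta and 72.1 % for theta.

**Weak link.** Mean age is rough at theta's large x. Integrating the rate gives the pool as 1 minus the exponential of minus x, all over x. I kept g. The pool became 0.734 for delta and 0.558 for theta, so I committed to 60.5 % and 70.0 %.

**The forecast.** It read the runs as “a nucleophile-independent reversible step”. It gave 61 % (56 % to 66 %) for delta and 70 % (64 % to 76 %) for theta, and said of the trend: it rises.

**The flask.** Delta gave 59.9 % and theta 69.5 %; across the range of nucleophile, it rises, by 9.5 percentage points.

    electrophile + nucleophile → acid set free + product (k = 0.00400 M⁻¹ s⁻¹)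
    nucleophile + acid set free ⇌ protonated nucleophile, settled at all times (K = 2500 M⁻¹)
    nucleophile + acid set free ⇌ idle adduct, settled at all times (K = 700 M⁻¹)
    electrophile ⇌ dormant form (K = 1.00, k = 0.00280 s⁻¹)

**The share again.** In delta at 40.0 min, the dormant form held 34.8 %, more than the product's 25.1 %. Electrophile over pool there was 0.535, against my reading of 0.538. A neighbour flask like delta, but with 0.80 M of electrophile, had 0.263 equiv of nucleophile and reached 12.5 % product. With that product, s gives 52.9 % reacted. The neighbour flask read 52.7 %.

(The numbers in the tables come from a simulation with made-up constants, and the scatter is random.)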